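**Strategy.** Ring B (C1 linker, C2 and C3 prenyl, C4 and C5 OH, C6 H) carries two identical prenyl groups on adjacent carbons. C2 lies ortho to no oxygen, beyond the reach of ortho-Claisen or directed-metalation logic. Both aryl–CH2 bonds are therefore formed at once. Ring B of a eugenol-derived 1,3-diarylpropane is dearomatised to its o-benzoquinone, whose only unsubstituted C2=C3 bond takes up butadiene in a Diels–Alder reaction. Rearomatisation gives a 5,8-dihydronaphthalene-1,2-diol. Cutting its lone alkene and olefinating both ends turns one fused ring into the two prenyl arms. The saturated linker is thus in place before any prenyl alkene exists.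

Key step: step 3

Assumption: the SMILES holds no stereocentre and no E/Z-stereogenic alkene (both alkenes end in CMe2). Kazinol J is therefore achiral, and the demand for a single enantiomer is met without an asymmetric step. The only stereocentres of the route (in 8) are transient.

Step 1
Reactants: 1 4-bromo-3-methoxyphenol
Product: 2 (4-bromo-3-methoxyphenoxy)triisopropylsilane
Conditions: TIPSCl (1.1 equiv), imidazole (2 equiv), DMF, 0 °C→rt
Reagents that add atoms: triisopropylsilyl chloride, CC(C)[Si](Cl)(C(C)C)C(C)C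
Why: Imidazole-promoted silylation of a phenol is routine, and the bulky TIPS ether is chosen because it should outlast the aqueous phosphate of step 2, the oxidants of steps 3 and 5 and the ylide of step 6 yet fall to fluoride in step 7.

Step 2
Reactants: 3 eugenol (4-allyl-2-methoxyphenol); 2 (4-bromo-3-methoxyphenoxy)triisopropylsilane
Product: 5 2-methoxy-4-{3-[2-methoxy-4-(triisopropylsilyloxy)phenyl]propyl}phenol, via bis-boryl adduct 4 (not isolated)
Conditions: 3, 9-BBN (2.2 equiv), THF, 0 °C→rt; then 2, PdCl2(dppf) (5 mol %), aq K3PO4, THF–DMF, 50 °C, degassed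
Reagents that add atoms: none
Why: Anti-Markovnikov hydroboration of the terminal alkene followed by B-alkyl Suzuki–Miyaura coupling forms the ring A–CH2 bond and delivers the saturated C3 linker directly, the second equivalent of 9-BBN being taken up by the phenol as a B–O bond that the aqueous base hydrolyses again.

Step 3
Reactants: 5 2-methoxy-4-{3-[2-methoxy-4-(triisopropylsilyloxy)phenyl]propyl}phenol; 6 buta-1,3-diene
Product: 8 (±)-cis-4-{3-[2-methoxy-4-(triisopropylsilyloxy)phenyl]propyl}-4a,5,8,8a-tetrahydronaphthalene-1,2-dione, via o-quinone 7 (not isolated)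
Conditions: IBX (1.05 equiv), THF, rt, dark; filter under Ar; then 4 Å MS, 6 (15 equiv, 20 wt % in toluene), sealed tube, rt→40 °C; volatiles removed, used crude
Reagents that add atoms: 2-iodoxybenzoic acid (IBX, adds one O), O=C1OI(=O)(O)c2ccccc12
Why: IBX binds the free phenol of 5, delivers oxygen to the methoxy-bearing ortho carbon and expels methanol (oxidative demethylation of a guaiacol), and the electron-poor C2=C3 bond of the resulting o-quinone 7 then undergoes a concerted normal-electron-demand [4+2] cycloaddition with s-cis butadiene, forming the C2–CH2 and C3–CH2 bonds together. The closest known reaction type is the Diels–Alder reaction of o-benzoquinones and 1,2-naphthoquinones as carbon dienophiles with acyclic 1,3-dienes. The one new ring, a cyclohexene fused at C2–C3, is closed by this intermolecular [4+2] cycloaddition. The two new stereocentres (C4a and C8a of 8, that is C2 and C3 of ring B) are cis because the addition is suprafacial on a ring cis-alkene; 8 is racemic and both centres are erased in step 4, so they have no bearing on the achiral target. Site selectivity is needed between C2=C3 and C6=C1, and the linker on C1 secures it by making C6=C1 trisubstituted, more electron-rich and hindered, while the symmetry of butadiene removes any regiochemical question. Periselectivity (quinone as dienophile rather than as hetero-diene, carbon diene or partner in self-dimerisation) and suppression of tautomerisation to the quinone methide rest on the large excess of an unhindered, unpolarised diene and on neutral, sieve-dried conditions.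

Step 4
Reactants: 8 (±)-cis-4-{3-[2-methoxy-4-(triisopropylsilyloxy)phenyl]propyl}-4a,5,8,8a-tetrahydronaphthalene-1,2-dione
Product: 9 1,2-bis(tert-butyldimethylsilyloxy)-4-{3-[2-methoxy-4-(triisopropylsilyloxy)phenyl]propyl}-5,8-dihydronaphthalene
Conditions: TBSOTf (2.5 equiv), Et3N (5 equiv), CH2Cl2, −78→0 °C
Reagents that add atoms: tert-butyldimethylsilyl triflate, CC(C)(C)[Si](C)(C)OS(=O)(=O)C(F)(F)F
Why: Aromatising double enol silylation of a quinone Diels–Alder adduct: TBSOTf activates the two carbonyl groups, Et3N removes the α-proton at C8a and the vinylogous γ-proton at C4a, and the gain of aromaticity drives formation of the catechol bis(silyl ether), which erases both stereocentres and never exposes the oxidisable free catechol.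

Step 5
Reactants: 9 1,2-bis(tert-butyldimethylsilyloxy)-4-{3-[2-methoxy-4-(triisopropylsilyloxy)phenyl]propyl}-5,8-dihydronaphthalene
Product: 10 2,2'-[3,4-bis(tert-butyldimethylsilyloxy)-6-{3-[2-methoxy-4-(triisopropylsilyloxy)phenyl]propyl}-1,2-phenylene]diacetaldehyde
Conditions: OsO4 (2 mol %), NaIO4 (4 equiv), 2,6-lutidine (2 equiv), 1,4-dioxane–H2O (3:1), rt; used without chromatography
Reagents that add atoms: sodium periodate (terminal source of both aldehyde oxygens), [Na+].[O-]I(=O)(=O)=O; osmium tetroxide (catalytic oxygen carrier), O=[Os](=O)(=O)=O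
Why: Lemieux–Johnson cleavage: the C6=C7 bond of the dihydronaphthalene is the only alkene in 9, so catalytic OsO4 dihydroxylates it and periodate cleaves the diol to the two arylacetaldehyde arms, as is known for 1,4-dihydronaphthalenes, while 2,6-lutidine buffers the medium and the aryl silyl ethers are inert.

Step 6
Reactants: 10 2,2'-[3,4-bis(tert-butyldimethylsilyloxy)-6-{3-[2-methoxy-4-(triisopropylsilyloxy)phenyl]propyl}-1,2-phenylene]diacetaldehyde
Product: 11 1,2-bis(tert-butyldimethylsilyloxy)-3,4-bis(3-methylbut-2-enyl)-5-{3-[2-methoxy-4-(triisopropylsilyloxy)phenyl]propyl}benzene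
Conditions: i-PrPPh3I (4 equiv), n-BuLi (3.8 equiv), THF, 0 °C; then 10, −78 °C→rt
Reagents that add atoms: isopropyltriphenylphosphonium iodide, CC(C)[P+](c1ccccc1)(c1ccccc1)c1ccccc1.[I-]
Why: Twofold Wittig olefination with the non-stabilised isopropylidene ylide turns each ArCH2CHO arm into a prenyl group, no E/Z question arises because the new alkene carbon carries two methyl groups, and excess ylide at low temperature should make carbonyl addition faster than enolisation.

Step 7
Reactants: 11 1,2-bis(tert-butyldimethylsilyloxy)-3,4-bis(3-methylbut-2-enyl)-5-{3-[2-methoxy-4-(triisopropylsilyloxy)phenyl]propyl}benzene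
Product: 12 Kazinol J (5-[3-(4-hydroxy-2-methoxyphenyl)propyl]-3,4-bis(3-methylbut-2-enyl)benzene-1,2-diol)
Conditions: TBAF (4 equiv), AcOH (4 equiv), THF, 0 °C→rt, Ar, degassed work-up
Reagents that add atoms: none
Why: Fluoride-driven cleavage of all three aryl silyl ethers is fast, and the acetic acid buffer keeps the catechol protonated (no autoxidation of a catecholate) without being acidic enough to cyclise the o-prenylphenol to a chroman.

**Compound list**

1 | 4-bromo-3-methoxyphenol | COc1cc(O)ccc1Br | starting material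
2 | (4-bromo-3-methoxyphenoxy)triisopropylsilane | COc1cc(O[Si](C(C)C)(C(C)C)C(C)C)ccc1Br | intermediate
3 | eugenol (4-allyl-2-methoxyphenol) | C=CCc1ccc(O)c(OC)c1 | starting material
4 | O,C-bis(9-BBN) adduct of eugenol: 9-{3-[4-(9-borabicyclo[3.3.1]nonan-9-yloxy)-3-methoxyphenyl]propyl}-9-borabicyclo[3.3.1]nonane | COc1cc(CCCB2C3CCCC2CCC3)ccc1OB1C2CCCC1CCC2 | intermediate
5 | 2-methoxy-4-{3-[2-methoxy-4-(triisopropylsilyloxy)phenyl]propyl}phenol | COc1cc(O[Si](C(C)C)(C(C)C)C(C)C)ccc1CCCc1ccc(O)c(OC)c1 | intermediate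
6 | buta-1,3-diene | C=CC=C | starting material
7 | 4-{3-[2-methoxy-4-(triisopropylsilyloxy)phenyl]propyl}cyclohexa-3,5-diene-1,2-dione | COc1cc(O[Si](C(C)C)(C(C)C)C(C)C)ccc1CCCC1=CC(=O)C(=O)C=C1 | intermediate
8 | (±)-cis-4-{3-[2-methoxy-4-(triisopropylsilyloxy)phenyl]propyl}-4a,5,8,8a-tetrahydronaphthalene-1,2-dione (racemic, one enantiomer drawn) | COc1cc(O[Si](C(C)C)(C(C)C)C(C)C)ccc1CCCC1=CC(=O)C(=O)[C@@H]2CC=CC[C@H]12 | intermediate
9 | 1,2-bis(tert-butyldimethylsilyloxy)-4-{3-[2-methoxy-4-(triisopropylsilyloxy)phenyl]propyl}-5,8-dihydronaphthalene | COc1cc(O[Si](C(C)C)(C(C)C)C(C)C)ccc1CCCc1cc(O[Si](C)(C)C(C)(C)C)c(O[Si](C)(C)C(C)(C)C)c2CC=CCc12 | intermediate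
10 | 2,2'-[3,4-bis(tert-butyldimethylsilyloxy)-6-{3-[2-methoxy-4-(triisopropylsilyloxy)phenyl]propyl}-1,2-phenylene]diacetaldehyde | COc1cc(O[Si](C(C)C)(C(C)C)C(C)C)ccc1CCCc1cc(O[Si](C)(C)C(C)(C)C)c(O[Si](C)(C)C(C)(C)C)c(CC=O)c1CC=O | intermediate
11 | 1,2-bis(tert-butyldimethylsilyloxy)-3,4-bis(3-methylbut-2-enyl)-5-{3-[2-methoxy-4-(triisopropylsilyloxy)phenyl]propyl}benzene | COc1cc(O[Si](C(C)C)(C(C)C)C(C)C)ccc1CCCc1cc(O[Si](C)(C)C(C)(C)C)c(O[Si](C)(C)C(C)(C)C)c(CC=C(C)C)c1CC=C(C)C | intermediate
12 | Kazinol J | COc1cc(O)ccc1CCCc1cc(O)c(O)c(CC=C(C)C)c1CC=C(C)C | target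

**Count.** Total steps: 7. Longest linear sequence: 7 steps (1→2→5→8→9→10→11→12).

**Steps most likely to fail**

Step 3 (key step).
- **Failure process:** o-quinone 7 may be consumed faster than it adds butadiene. The competing processes are self-dimerisation, tautomerisation to the quinone methide at the benzylic CH2, hetero-Diels–Alder addition across the O=C–C=O unit, and redox exchange with adduct that enolises too early.
- **Fallback (sets out from 2, comes back at 9):** the cycloaddition is moved to the robust p-quinone series and the linker is attached afterwards. Stille allylation of 2 (allyltributylstannane, Pd(PPh3)4, toluene, 100 °C) should give 1-allyl-2-methoxy-4-(triisopropylsilyloxy)benzene F1. Commercial 2-methoxy-1,4-benzoquinone and 6 (toluene, 60 °C) should combine at the unsubstituted double bond to give (±)-cis-2-methoxy-4a,5,8,8a-tetrahydronaphthalene-1,4-dione F2. Et3N enolises this to 2-methoxy-5,8-dihydronaphthalene-1,4-diol F3. The less hindered hydroxyl, remote from the methoxy group, is triflated (PhNTf2, K2CO3, THF) to give 4-hydroxy-3-methoxy-5,8-dihydronaphthalen-1-yl trifluoromethanesulfonate F4. Hydroboration of F1 (9-BBN, 1.0 equiv) gives 9-{3-[2-methoxy-4-(triisopropylsilyloxy)phenyl]propyl}-9-borabicyclo[3.3.1]nonane F5. Its B-alkyl Suzuki–Miyaura coupling with F4 (PdCl2(dppf), aq K3PO4) gives 2-methoxy-4-{3-[2-methoxy-4-(triisopropylsilyloxy)phenyl]propyl}-5,8-dihydronaphthalen-1-ol F6. IBX removes the methyl group oxidatively to give 4-{3-[2-methoxy-4-(triisopropylsilyloxy)phenyl]propyl}-5,8-dihydronaphthalene-1,2-dione F7. Aqueous Na2S2O4 reduces this in the same flask to 4-{3-[2-methoxy-4-(triisopropylsilyloxy)phenyl]propyl}-5,8-dihydronaphthalene-1,2-diol F8. TBSCl and imidazole then give 9.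

Step 6.
- **Failure process:** the strongly basic ylide may deprotonate the benzylic α-CH2 of the arylacetaldehyde arms. This opens the way to intramolecular aldol condensation between the two neighbouring arms or to an incomplete second olefination.
- **Fallback (sets out from 10, comes back at 11):** olefination with a non-basic stabilised ylide, followed by reduction of the ester carbons to methyl groups. (Carbethoxyethylidene)triphenylphosphorane (CH2Cl2, rt) should give diethyl (2E,2'E)-4,4'-[3,4-bis(tert-butyldimethylsilyloxy)-6-{3-[2-methoxy-4-(triisopropylsilyloxy)phenyl]propyl}-1,2-phenylene]bis(2-methylbut-2-enoate) F9. DIBAL-H (CH2Cl2, −78 °C) gives the corresponding (2E,2'E)-bis(2-methylbut-2-en-1-ol) F10. Appel bromination (CBr4, PPh3, CH2Cl2, 0 °C) gives the corresponding bis[(E)-4-bromo-3-methylbut-2-enyl]arene F11. LiEt3BH (THF, 0 °C) replaces both bromides by hydride to give 11. The alkene geometry loses its meaning once CH2Br has become CH3.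

Step 2.
- **Failure process:** the TIPS ether may be lost in the warm aqueous base, or oxidative addition of the electron-rich, ortho-substituted bromide may be so slow that protodeboronation of 4 wins.
- **Fallback (sets out from 2 and 3, comes back at 5):** Mizoroki–Heck arylation of eugenol under an anhydrous amine base, then hydrogenation. Pd(OAc)2, P(o-tol)3, Et3N, DMF, 100 °C should give two alkene-position isomers. These are 2-methoxy-4-{(E)-3-[2-methoxy-4-(triisopropylsilyloxy)phenyl]prop-2-enyl}phenol F12 and 2-methoxy-4-{(E)-3-[2-methoxy-4-(triisopropylsilyloxy)phenyl]prop-1-enyl}phenol F13. Both are reduced (H2, Pd/C, EtOAc, rt) to 5, at a stage where no prenyl group is present yet.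

**Further compounds**

F1 | step 3 | 1-allyl-2-methoxy-4-(triisopropylsilyloxy)benzene | C=CCc1ccc(O[Si](C(C)C)(C(C)C)C(C)C)cc1OC
F2 | step 3 | (±)-cis-2-methoxy-4a,5,8,8a-tetrahydronaphthalene-1,4-dione (racemic, one enantiomer drawn) | COC1=CC(=O)[C@H]2CC=CC[C@H]2C1=O
F3 | step 3 | 2-methoxy-5,8-dihydronaphthalene-1,4-diol | COc1cc(O)c2CC=CCc2c1O
F4 | step 3 | 4-hydroxy-3-methoxy-5,8-dihydronaphthalen-1-yl trifluoromethanesulfonate | COc1cc(OS(=O)(=O)C(F)(F)F)c2CC=CCc2c1O
F5 | step 3 | 9-{3-[2-methoxy-4-(triisopropylsilyloxy)phenyl]propyl}-9-borabicyclo[3.3.1]nonane | COc1cc(O[Si](C(C)C)(C(C)C)C(C)C)ccc1CCCB1C2CCCC1CCC2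
F6 | step 3 | 2-methoxy-4-{3-[2-methoxy-4-(triisopropylsilyloxy)phenyl]propyl}-5,8-dihydronaphthalen-1-ol | COc1cc(O[Si](C(C)C)(C(C)C)C(C)C)ccc1CCCc1cc(OC)c(O)c2CC=CCc12
F7 | step 3 | 4-{3-[2-methoxy-4-(triisopropylsilyloxy)phenyl]propyl}-5,8-dihydronaphthalene-1,2-dione | COc1cc(O[Si](C(C)C)(C(C)C)C(C)C)ccc1CCCC1=CC(=O)C(=O)C2=C1CC=CC2
F8 | step 3 | 4-{3-[2-methoxy-4-(triisopropylsilyloxy)phenyl]propyl}-5,8-dihydronaphthalene-1,2-diol | COc1cc(O[Si](C(C)C)(C(C)C)C(C)C)ccc1CCCc1cc(O)c(O)c2CC=CCc12
F9 | step 6 | diethyl (2E,2'E)-4,4'-[3,4-bis(tert-butyldimethylsilyloxy)-6-{3-[2-methoxy-4-(triisopropylsilyloxy)phenyl]propyl}-1,2-phenylene]bis(2-methylbut-2-enoate) | COc1cc(O[Si](C(C)C)(C(C)C)C(C)C)ccc1CCCc1cc(O[Si](C)(C)C(C)(C)C)c(O[Si](C)(C)C(C)(C)C)c(C/C=C(\C)C(=O)OCC)c1C/C=C(\C)C(=O)OCC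
F10 | step 6 | (2E,2'E)-4,4'-[3,4-bis(tert-butyldimethylsilyloxy)-6-{3-[2-methoxy-4-(triisopropylsilyloxy)phenyl]propyl}-1,2-phenylene]bis(2-methylbut-2-en-1-ol) | COc1cc(O[Si](C(C)C)(C(C)C)C(C)C)ccc1CCCc1cc(O[Si](C)(C)C(C)(C)C)c(O[Si](C)(C)C(C)(C)C)c(C/C=C(\C)CO)c1C/C=C(\C)CO
F11 | step 6 | 1,2-bis(tert-butyldimethylsilyloxy)-3,4-bis[(E)-4-bromo-3-methylbut-2-enyl]-5-{3-[2-methoxy-4-(triisopropylsilyloxy)phenyl]propyl}benzene | COc1cc(O[Si](C(C)C)(C(C)C)C(C)C)ccc1CCCc1cc(O[Si](C)(C)C(C)(C)C)c(O[Si](C)(C)C(C)(C)C)c(C/C=C(\C)CBr)c1C/C=C(\C)CBr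
F12 | step 2 | 2-methoxy-4-{(E)-3-[2-methoxy-4-(triisopropylsilyloxy)phenyl]prop-2-enyl}phenol | COc1cc(O[Si](C(C)C)(C(C)C)C(C)C)ccc1/C=C/Cc1ccc(O)c(OC)c1
F13 | step 2 | 2-methoxy-4-{(E)-3-[2-methoxy-4-(triisopropylsilyloxy)phenyl]prop-1-enyl}phenol | COc1cc(O[Si](C(C)C)(C(C)C)C(C)C)ccc1C/C=C/c1ccc(O)c(OC)c1
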